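**Retrosynthetic overview**
- Numbering: lactone carbonyl C1, ring carbons C2–C5, chain C6–C20. The strategy rests on the unbranched C3–C8 run oxygenated at C3, C5 and C7, whose C5/C7 carbinols are syn (5R,7R in the target); this is the pattern 2-deoxyribose-5-phosphate aldolase (DERA) builds from chloroacetaldehyde and two acetaldehydes.
- Lactone ring (O, C1–C5): opened to a 5-hydroxy-3-oxo ester, made by acetate Claisen condensation (C2–C3) on a C3 carboxylic acid.
- C8–C9: lithiated C9 dithiane of the C9–C20 fragment plus the C7–C8 epoxide; C9–OH by 1,3-anti reduction directed by C7–OH; C11 by asymmetric hydrogenation of methyl 3-oxododecanoate.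
- C6–C7 and C4–C5: tandem enzymatic aldol giving the lactol (ring O, C3–C7).
- Ring order: lactol ring first (step 1, opened in step 2), oxirane C7–C8 (step 3, opened in step 9), dihydropyranone ring last (step 16).

Key step: step 1

Remark: the target is treated as the enol of a 3-oxo δ-lactone, target numbering is used for all intermediates, and CIP letters quoted for an intermediate refer to that compound (the same spatial arrangement changes letter as substituent priorities change).

Step 1
Reactants: 1 chloroacetaldehyde; 2 acetaldehyde (two equivalents)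
Product: 5 (4R,6S)-6-(chloromethyl)oxane-2,4-diol (lactol; anomeric mixture), via (S)-4-chloro-3-hydroxybutanal 3 (not isolated), via (3R,5S)-6-chloro-3,5-dihydroxyhexanal 4 (not isolated)
Conditions: 2-deoxy-D-ribose-5-phosphate aldolase (E. coli, cell-free extract), H2O, pH 7.2 (NaHCO3), 20–25 °C, slow co-feed of aqueous 1 and 2 (2.1 equiv); then acetone, filtration, EtOAc extraction
Reagents that add atoms: none
Why: The active-site lysine condenses with acetaldehyde to an enamine that adds to the carbonyl of chloroacetaldehyde (bond C6–C7) and, after hydrolysis, releases aldehyde 3, which the enzyme takes up again as acceptor for a second enamine addition (bond C4–C5) to give 4. The C7 hydroxyl of 4 then adds to the C3 aldehyde in a 6-exo-trig hemiacetalisation, and lactol 5 is the resting form that withdraws the aldehyde from further turnover. This is the known sequential aldol addition of this lysine (Schiff base) aldolase, the reaction type used for chlorinated statin side-chain lactols. C7 and C5 are both fixed by the enzyme, which presents the same face of the bound enamine to each acceptor, so the two carbinols should come out syn and in the absolute sense of the target (S at C7 and R at C5 by CIP in 5). The step needs donor/acceptor and sequence selectivity among three enolisable aldehydes; the pocket uses only acetaldehyde as donor, the alpha-chloro aldehyde enters as first acceptor, and slow co-feeding keeps acetaldehyde self-addition low. Ring closure of the double adduct limits the chain to two additions.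

Step 2
Reactants: 5 (4R,6S)-6-(chloromethyl)oxane-2,4-diol
Product: 6 (3S,5S)-6-chlorohexane-1,3,5-triol
Conditions: NaBH4, EtOH, 0 °C → rt; acetone quench, evaporate, silica plug (EtOAc/MeOH), no aqueous work-up
Reagents that add atoms: none
Why: Borohydride reduction of the open hydroxy aldehyde in equilibrium with the lactol should give the triol without touching C5, C7 or the primary chloride; any early epoxide closure in the basic medium only anticipates step 3.

Step 3
Reactants: 6 (3S,5S)-6-chlorohexane-1,3,5-triol
Product: 7 (3S)-4-[(2S)-oxiran-2-yl]butane-1,3-diol (C7–C8 epoxide, free C3/C5 diol)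
Conditions: K2CO3 (1.5 equiv), MeOH, 0 °C → rt; filter, evaporate below 30 °C, triturate with EtOAc
Reagents that add atoms: none
Why: Intramolecular Williamson etherification (3-exo-tet) of the C7 alkoxide on C8–Cl is far faster than the other ring sizes open to the C3 and C5 hydroxyls, and C7 keeps its configuration because its C–O bond is not broken.

Step 4
Reactants: 7 (3S)-4-[(2S)-oxiran-2-yl]butane-1,3-diol
Product: 8 (2S)-2-[(2S)-2,4-bis(tert-butyldimethylsilyloxy)butyl]oxirane
Conditions: TBSCl (2.4 equiv), imidazole (5 equiv), DMF, 0 °C → rt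
Reagents that add atoms: tert-butyldimethylsilyl chloride, CC(C)(C)[Si](C)(C)Cl
Why: Standard imidazole-mediated silylation masks the C3 (primary) and C5 (secondary) hydroxyls as ethers that tolerate the organolithium step and can later be told apart by their steric difference; the terminal epoxide is inert under these conditions.

Step 5
Reactants: 9 methyl 3-oxododecanoate
Product: 10 methyl (3S)-3-hydroxydodecanoate
Conditions: H2 (50 bar), RuCl2[(S)-BINAP] (0.2 mol%), MeOH, 50 °C
Reagents that add atoms: none
Why: Noyori asymmetric hydrogenation of a beta-keto ester; the chelated keto ester is reduced from the face dictated by the (S)-BINAP ligand, which sets the C11 carbinol as S.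

Step 6
Reactants: 10 methyl (3S)-3-hydroxydodecanoate
Product: 11 methyl (3S)-3-(tert-butyldimethylsilyloxy)dodecanoate
Conditions: TBSCl, imidazole, DMF, rt
Reagents that add atoms: tert-butyldimethylsilyl chloride, CC(C)(C)[Si](C)(C)Cl
Why: Routine silylation; the C11 oxygen must be capped so that it survives dithiane metalation and cannot direct the later C9 reduction.

Step 7
Reactants: 11 methyl (3S)-3-(tert-butyldimethylsilyloxy)dodecanoate
Product: 12 (3S)-3-(tert-butyldimethylsilyloxy)dodecanal
Conditions: i-Bu2AlH (1.1 equiv), CH2Cl2, −78 °C; MeOH, then aq. KNaC4H4O6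
Reagents that add atoms: none
Why: Partial reduction of the ester; the tetrahedral aluminium hemiacetal is stable at −78 °C and collapses to the aldehyde only on work-up.

Step 8
Reactants: 12 (3S)-3-(tert-butyldimethylsilyloxy)dodecanal
Product: 13 2-[(2S)-2-(tert-butyldimethylsilyloxy)undecyl]-1,3-dithiane
Conditions: HS(CH2)3SH (1.2 equiv), MgBr2·OEt2 (0.3 equiv), Et2O, 0 °C → rt
Reagents that add atoms: propane-1,3-dithiol, SCCCS
Why: Lewis-acid thioacetalisation of the aldehyde under mild conditions that leave the beta-silyloxy group in place; the dithiane carbon is the future C9.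

Step 9
Reactants: 13 2-[(2S)-2-(tert-butyldimethylsilyloxy)undecyl]-1,3-dithiane; 8 (2S)-2-[(2S)-2,4-bis(tert-butyldimethylsilyloxy)butyl]oxirane
Product: 15 (2S,4S)-4,6-bis(tert-butyldimethylsilyloxy)-1-{2-[(2S)-2-(tert-butyldimethylsilyloxy)undecyl]-1,3-dithian-2-yl}hexan-2-ol (C7 alcohol with C9 dithiane), via lithiated dithiane 14 (not isolated)
Conditions: 13 (1.3 equiv), t-BuLi (1.3 equiv), THF/HMPA (10:1), −78 °C, 10 min; then 8, −78 → −30 °C; aq. NH4Cl
Reagents that add atoms: none
Why: Corey–Seebach umpolung; the 2-lithio-1,3-dithiane opens the terminal epoxide by SN2 attack at the unsubstituted C8 (bond C8–C9), which frees the C7 hydroxyl with its configuration unchanged.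

Step 10
Reactants: 15 C7 alcohol with C9 dithiane
Product: 16 (3S,5S,9S)-1,3,9-tris(tert-butyldimethylsilyloxy)-5-hydroxyoctadecan-7-one (C7 hydroxy C9 ketone)
Conditions: MeI (10 equiv), CaCO3 (5 equiv), MeCN/H2O (9:1), 40 °C
Reagents that add atoms: water, O
Why: Alkylative dithiane hydrolysis (S-methylation, ring opening, capture of the thionium ion by water) under carbonate buffering, which should spare the silyl ethers and the beta-hydroxy ketone.

Step 11
Reactants: 16 C7 hydroxy C9 ketone
Product: 17 (3S,5R,7R,9S)-1,3,9-tris(tert-butyldimethylsilyloxy)octadecane-5,7-diol (7,9-anti diol)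
Conditions: Me4NBH(OAc)3 (5 equiv), MeCN/AcOH (1:1), −30 °C; aq. KNaC4H4O6
Reagents that add atoms: none
Why: Evans–Saksena reduction; the C7 hydroxyl exchanges onto boron and delivers hydride intramolecularly through a chair transition state, setting C9 anti to C7 (and hence syn to C11), while the silylated C11 oxygen cannot compete as a directing group.

Step 12
Reactants: 17 7,9-anti diol
Product: 18 (4R,6R)-4-[(2S)-2,4-bis(tert-butyldimethylsilyloxy)butyl]-6-[(2S)-2-(tert-butyldimethylsilyloxy)undecyl]-2,2-dimethyl-1,3-dioxane (C7/C9 acetonide)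
Conditions: 2,2-dimethoxypropane, PPTS (5 mol%), CH2Cl2, 0 °C → rt
Reagents that add atoms: 2,2-dimethoxypropane, COC(C)(C)OC
Why: Acid-catalysed transketalisation ties the only two free hydroxyls into an isopropylidene acetal, so that no hydroxyl can trap the C3 aldehyde or acid in the coming oxidation.

Step 13
Reactants: 18 C7/C9 acetonide
Product: 19 primary C3 alcohol (C5 and C11 tert-butyldimethylsilyl ethers and C7/C9 acetonide retained)
Conditions: HF·pyridine, pyridine, THF, 0 °C → rt
Reagents that add atoms: none
Why: Buffered fluoride cleaves the unhindered primary silyl ether much faster than the two secondary ones and leaves the acetonide untouched (steric differentiation of silyl ethers).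

Step 14
Reactants: 19 primary C3 alcohol
Product: 20 C3 carboxylic acid (3-silyloxy acid; C1 and C2 not yet present)
Conditions: TEMPO (10 mol%), NaClO2 (2 equiv), NaOCl (3 mol%), MeCN/phosphate buffer pH 6.7, 35 °C
Reagents that add atoms: sodium chlorite, [Na+].[O-]Cl=O
Why: TEMPO/chlorite oxidation takes the primary alcohol through the aldehyde to the acid at near-neutral pH, conditions under which acetonide and silyl ethers should hold and the beta-silyloxy group should not eliminate.

Step 15
Reactants: 20 C3 carboxylic acid; 21 tert-butyl acetate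
Product: 24 tert-butyl 3-oxo ester (C1–C20 chain; C5 and C11 silyl ethers, C7/C9 acetonide), via acyl imidazolide 22 (not isolated), via lithium enolate of tert-butyl acetate 23 (not isolated)
Conditions: 20, CDI (1.2 equiv), THF, rt, 1 h; 21 (3.5 equiv), LiN(i-Pr)2 (3.5 equiv, commercial solution), THF, −78 °C; imidazolide solution added at −78 °C; aq. NH4Cl
Reagents that add atoms: none
Why: Crossed Claisen condensation of an acyl imidazolide with the ester enolate (bond C2–C3); excess enolate deprotonates the product at C2, which stops a second addition and protects the C5 silyloxy group from beta-elimination.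

Step 16
Reactants: 24 tert-butyl 3-oxo ester
Product: 26 target, (6R)-4-hydroxy-6-[(2R,4S,6S)-2,4,6-trihydroxypentadecyl]-5,6-dihydro-2H-pyran-2-one, via tetrol keto ester 25 (not isolated)
Conditions: 48% aq. HF/MeCN (1:19), 0 °C → rt; evaporate with toluene; then TFA/CH2Cl2 (1:4), 0 °C → rt; evaporate, MeOH
Reagents that add atoms: none
Why: Aqueous HF removes both silyl ethers and hydrolyses the acetonide while the tert-butyl ester survives, and TFA then cleaves that ester with lactonisation by the C5 hydroxyl (6-exo-trig addition–elimination at C1) to the enolised 3-oxo δ-lactone, the stable tautomer; no stereocenter is touched.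

**Compound list**
1 | chloroacetaldehyde | ClCC=O | starting material
2 | acetaldehyde | CC=O | starting material
3 | (S)-4-chloro-3-hydroxybutanal | ClC[C@@H](O)CC=O | intermediate (not isolated)
4 | (3R,5S)-6-chloro-3,5-dihydroxyhexanal | ClC[C@@H](O)C[C@@H](O)CC=O | intermediate (not isolated)
5 | (4R,6S)-6-(chloromethyl)oxane-2,4-diol, anomeric mixture | ClC[C@@H]1C[C@@H](O)CC(O)O1 | intermediate
6 | (3S,5S)-6-chlorohexane-1,3,5-triol | ClC[C@@H](O)C[C@@H](O)CCO | intermediate
7 | (3S)-4-[(2S)-oxiran-2-yl]butane-1,3-diol | OCC[C@H](O)C[C@H]1CO1 | intermediate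
8 | (2S)-2-[(2S)-2,4-bis(tert-butyldimethylsilyloxy)butyl]oxirane | CC(C)(C)[Si](C)(C)OCC[C@H](O[Si](C)(C)C(C)(C)C)C[C@H]1CO1 | intermediate
9 | methyl 3-oxododecanoate | CCCCCCCCCC(=O)CC(=O)OC | starting material
10 | methyl (3S)-3-hydroxydodecanoate | CCCCCCCCC[C@H](O)CC(=O)OC | intermediate
11 | methyl (3S)-3-(tert-butyldimethylsilyloxy)dodecanoate | CCCCCCCCC[C@H](O[Si](C)(C)C(C)(C)C)CC(=O)OC | intermediate
12 | (3S)-3-(tert-butyldimethylsilyloxy)dodecanal | CCCCCCCCC[C@H](O[Si](C)(C)C(C)(C)C)CC=O | intermediate
13 | 2-[(2S)-2-(tert-butyldimethylsilyloxy)undecyl]-1,3-dithiane | CCCCCCCCC[C@H](O[Si](C)(C)C(C)(C)C)CC1SCCCS1 | intermediate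
14 | 2-lithio-2-[(2S)-2-(tert-butyldimethylsilyloxy)undecyl]-1,3-dithiane | CCCCCCCCC[C@H](O[Si](C)(C)C(C)(C)C)CC1([Li])SCCCS1 | intermediate (not isolated)
15 | (2S,4S)-4,6-bis(tert-butyldimethylsilyloxy)-1-{2-[(2S)-2-(tert-butyldimethylsilyloxy)undecyl]-1,3-dithian-2-yl}hexan-2-ol | CCCCCCCCC[C@H](O[Si](C)(C)C(C)(C)C)CC1(SCCCS1)C[C@@H](O)C[C@@H](O[Si](C)(C)C(C)(C)C)CCO[Si](C)(C)C(C)(C)C | intermediate
16 | (3S,5S,9S)-1,3,9-tris(tert-butyldimethylsilyloxy)-5-hydroxyoctadecan-7-one | CCCCCCCCC[C@H](O[Si](C)(C)C(C)(C)C)CC(=O)C[C@@H](O)C[C@@H](O[Si](C)(C)C(C)(C)C)CCO[Si](C)(C)C(C)(C)C | intermediate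
17 | (3S,5R,7R,9S)-1,3,9-tris(tert-butyldimethylsilyloxy)octadecane-5,7-diol | CCCCCCCCC[C@H](O[Si](C)(C)C(C)(C)C)C[C@H](O)C[C@@H](O)C[C@@H](O[Si](C)(C)C(C)(C)C)CCO[Si](C)(C)C(C)(C)C | intermediate
18 | (4R,6R)-4-[(2S)-2,4-bis(tert-butyldimethylsilyloxy)butyl]-6-[(2S)-2-(tert-butyldimethylsilyloxy)undecyl]-2,2-dimethyl-1,3-dioxane | CCCCCCCCC[C@H](O[Si](C)(C)C(C)(C)C)C[C@H]1C[C@@H](OC(C)(C)O1)C[C@@H](O[Si](C)(C)C(C)(C)C)CCO[Si](C)(C)C(C)(C)C | intermediate
19 | primary C3 alcohol of 18 (C5, C11 silyl ethers; C7/C9 acetonide) | CCCCCCCCC[C@H](O[Si](C)(C)C(C)(C)C)C[C@H]1C[C@@H](OC(C)(C)O1)C[C@@H](O[Si](C)(C)C(C)(C)C)CCO | intermediate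
20 | C3 carboxylic acid (C5, C11 silyl ethers; C7/C9 acetonide) | CCCCCCCCC[C@H](O[Si](C)(C)C(C)(C)C)C[C@H]1C[C@@H](OC(C)(C)O1)C[C@@H](O[Si](C)(C)C(C)(C)C)CC(=O)O | intermediate
21 | tert-butyl acetate | CC(=O)OC(C)(C)C | starting material
22 | acyl imidazolide of 20 | CCCCCCCCC[C@H](O[Si](C)(C)C(C)(C)C)C[C@H]1C[C@@H](OC(C)(C)O1)C[C@@H](O[Si](C)(C)C(C)(C)C)CC(=O)n2ccnc2 | intermediate (not isolated)
23 | lithium enolate of tert-butyl acetate | C=C(O[Li])OC(C)(C)C | intermediate (not isolated)
24 | tert-butyl 3-oxo ester (C5, C11 silyl ethers; C7/C9 acetonide) | CCCCCCCCC[C@H](O[Si](C)(C)C(C)(C)C)C[C@H]1C[C@@H](OC(C)(C)O1)C[C@@H](O[Si](C)(C)C(C)(C)C)CC(=O)CC(=O)OC(C)(C)C | intermediate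
25 | tert-butyl 5,7,9,11-tetrahydroxy-3-oxoicosanoate (5,7-syn; 7,9-anti; 9,11-syn) | CCCCCCCCC[C@H](O)C[C@H](O)C[C@@H](O)C[C@@H](O)CC(=O)CC(=O)OC(C)(C)C | intermediate (not isolated)
26 | (6R)-4-hydroxy-6-[(2R,4S,6S)-2,4,6-trihydroxypentadecyl]-5,6-dihydro-2H-pyran-2-one | CCCCCCCCC[C@H](O)C[C@H](O)C[C@@H](O)C[C@@H]1CC(O)=CC(=O)O1 | target

**Totals**
Total step count: 16. Longest linear sequence: 12 steps (steps 1–4 and 9–16; the fragment branch, steps 5–8 and 9–16, is equally long).

**Steps most likely to fail**

Step 1. The enzyme may lose activity at preparative aldehyde concentration through covalent modification by the two aldehydes, and acetaldehyde self-addition may erode the crossed sequence. The fallback gives up the enzymatic C–C formation and sets out from tert-butyl acetate 21, used as its lithium enolate 23, and purchased ethyl (S)-4-chloro-3-hydroxybutanoate (ClC[C@@H](O)CC(=O)OCC). A crossed Claisen condensation (excess 23, THF, −78 → −40 °C) should give tert-butyl (5S)-6-chloro-5-hydroxy-3-oxohexanoate F1. Narasaka–Prasad syn reduction (Et2BOMe, NaBH4, THF/MeOH, −78 °C) should give tert-butyl (3R,5S)-6-chloro-3,5-dihydroxyhexanoate F2. Reduction of the ester (LiBH4, THF, 0 °C → rt) returns to the route at chlorotriol 6.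

Step 9. Metalation of the 2-alkyl dithiane may be slow or incomplete, or the lithiated species may lose silanolate by beta-elimination before it meets the epoxide. The fallback sets out from epoxide 8 and assembles the dithiane in the same flask by a silyl-migration linchpin coupling. Commercial 2-(tert-butyldimethylsilyl)-1,3-dithiane (CC(C)(C)[Si](C)(C)C1SCCCS1) is metalated (t-BuLi, Et2O, −78 → −45 °C) to 2-lithio-2-(tert-butyldimethylsilyl)-1,3-dithiane F3. This opens (S)-2-nonyloxirane (CCCCCCCCC[C@H]1CO1, accessible by hydrolytic kinetic resolution of the racemate) to the lithium alkoxide of (2S)-1-[2-(tert-butyldimethylsilyl)-1,3-dithian-2-yl]undecan-2-ol F4. Adding 8 in THF/HMPA triggers a 1,4-Brook shift of silicon from carbon to oxygen, which forms the lithiated dithiane 14 in the presence of the epoxide and returns to the route at alcohol 15.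

Step 16. The free 3-oxo acid may decarboxylate before the ring closes, or the material may be diverted through the C3/C7 hemiketal and its dehydration under strong acid. The fallback sets out from 24 and closes the lactone thermally under neutral conditions before C7–OH is unveiled. HF·pyridine in pyridine/THF should remove both silyl ethers and give the C7/C9-acetonide diol keto ester F5. Heating F5 in dilute toluene at 110 °C should expel tert-butanol to an acylketene that the C5 hydroxyl traps as the acetonide-protected hydroxy pyranone F6. Mild hydrolysis of the acetonide (AcOH/H2O 4:1, 40 °C) returns to the route at target 26.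

**Further compounds**
F1 | step 1 | tert-butyl (5S)-6-chloro-5-hydroxy-3-oxohexanoate | ClC[C@@H](O)CC(=O)CC(=O)OC(C)(C)C
F2 | step 1 | tert-butyl (3R,5S)-6-chloro-3,5-dihydroxyhexanoate | ClC[C@@H](O)C[C@@H](O)CC(=O)OC(C)(C)C
F3 | step 9 | 2-lithio-2-(tert-butyldimethylsilyl)-1,3-dithiane | CC(C)(C)[Si](C)(C)C1([Li])SCCCS1
F4 | step 9 | lithium alkoxide of (2S)-1-[2-(tert-butyldimethylsilyl)-1,3-dithian-2-yl]undecan-2-ol | CCCCCCCCC[C@H](O[Li])CC1(SCCCS1)[Si](C)(C)C(C)(C)C
F5 | step 16 | tert-butyl 5,11-dihydroxy-3-oxoicosanoate C7/C9 acetonide | CCCCCCCCC[C@H](O)C[C@H]1C[C@@H](OC(C)(C)O1)C[C@@H](O)CC(=O)CC(=O)OC(C)(C)C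
F6 | step 16 | C7/C9 acetonide of target 26 | CCCCCCCCC[C@H](O)C[C@H]1C[C@@H](OC(C)(C)O1)C[C@@H]2CC(O)=CC(=O)O2
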